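1. The closed vessel of Tuesday's flask looks nearly like the beta run: the substrate, reagent and free catalyst charges match, and scavenger stands at 1.50 equiv against 2.2 equiv.

in all of them: substrate 0.050 M

| run | reagent | scavenger | free catalyst | remark | time |
|---|---|---|---|---|---|
| beta | 1.2 equiv | 2.2 equiv | 4.4 mol% | run made earlier |  |
| Sunday's | 0.400 equiv | 1.50 equiv | 20 mol% |  | 2.5 d |
| Tuesday's | 1.20 equiv | 1.50 equiv | 4.4 mol% |  | 2.5 d |

- beta (time / h: product / %): 1.00: 1.2; 2.00: 3.0; 5.00: 8.4; 12.0: 18.9

(each reading ± 0.5 percentage points)

- no earlier run changes the charge of free catalyst; that part of a forecast is a guess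
- no earlier run changes the charge of scavenger; that part of a forecast is a guess

- the winner by amount of product, in percent of the substrate charged; "neither" if no more than 2 percentage points parts them (Sunday's / Tuesday's / neither)
- how much product is there at the end, in percent of the substrate charged: Sunday's
- how much product is there at the end, in percent of the substrate charged: Tuesday's

2. We reckon with the fraction left, not the fraction made. The beta run has 81.1 % of its substrate left after 12.0 h. Read as first order, that gives a constant of 0.0175 /h, with the scatter of that reading.

3. No run tests the scavenger, so we guess that Tuesday's flask keeps this constant. Over 2.5 d, its fraction left is 35.1 %, which gives 64.9 % product.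

4. Reagent sets a second limit if one reagent makes one product. For Sunday's flask the floor is 60.0 %, the fraction of the substrate that stays out of product once the reagent is used up. Reagent is the limiting reagent there, at 0.400 equiv. Tuesday's flask, at 1.20 equiv, has a floor of 0 %.

5. Does Sunday's flask reach its floor? We guess that the constant grows with the catalyst charge. Rate by itself then reckons 0.856 % left, far less than the floor. So we commit to 40.0 % for Sunday's flask and 64.9 % for Tuesday's.

6. The forecast names Tuesday's. It gives Sunday's flask 38 % (30 % to 40.5 %) and Tuesday's 62 % (46 % to 75 %), holding that “reagent caps product at 40%”. Our figures are higher than its two.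

7. The flasks give Tuesday's as the winner: Sunday's 40.0 %, Tuesday's 73.4 %.

    substrate + free catalyst ⇌ catalyst intermediate A (K = 60.0 /M, k = 0.0243 /M/s)
    reagent + catalyst intermediate A ⇌ catalyst intermediate B (K = 39.0 /M, k = 0.0268 /M/s)
    catalyst intermediate B ⇌ released group + catalyst intermediate C (K = 0.0747 M, k = 2.51 × 10⁻⁴ /s)
    catalyst intermediate C → catalyst intermediate D (k = 0.0296 /s)
    catalyst intermediate D → free catalyst + product (k = 0.00101 /s)
    reagent + released group ⇌ idle adduct, settled at all times (K = 61.0 /M)
    scavenger + released group → scavenged by-product (k = 0.0167 /M/s)

8. Sunday's flask ends on its floor of 60.0 %, as free substrate 48 % plus 11.8 % of the substrate in catalyst intermediate A. The neighbour with 0.240 equiv of reagent has a floor of 76.0 %; it holds 62.9 % plus 13.1 %, with 24.0 % product. In Sunday's flask, the turning of catalyst intermediate B into released group and catalyst intermediate C had half its turnover done by 0.268 d, and the run lasted 9.33 times as long. After 1.25 d, that step had 98 % of its turnover behind it.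

Readings and results come from a simulation from invented constants.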